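## The problem

- Target 21 is a tetrahydrofuran in which all four ring carbons are stereogenic. C2 and C5 each carry a 4-hydroxy-3-methoxyphenyl group, C3 is a tertiary methyl carbinol and C4 a methyl-bearing methine. Ring atoms are numbered O1, C2–C5 as in the target throughout, also for open-chain intermediates.
- In the (2R,3S,4S,5S) isomer the C2 aryl is trans to the C3 hydroxyl, the two methyl groups are trans, the C4 methyl is cis to the C5 aryl, and the two aryl groups are trans. The cis C4/C5 pair is the one that neither equilibration nor a hydride delivered to a C5 cation is expected to give.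
- C3 cannot be made by carbonyl reduction and cannot be corrected later. It is therefore best bought and used as the controlling element: its oxygen can hold a metal toward C4 (enolate) and toward C2 (ketone), and in the ring its oxygen and methyl fix the conformation of a cation at C5.
- Both ring C–O bonds are benzylic to electron-rich arenes, so they ionise with acid and can cleave on long hydrogenolysis. The phenols need a mask that survives organometallic reagents. Every intermediate with the C3 hydroxyl β to a carbonyl group is open to retro-aldol cleavage or dehydration under base, and C4–H stays α to a carbonyl group until late.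
- The two aryl groups are identical, so one aryl bromide serves twice, but C2 and C5 are completed in different ways and their carboxyl precursors must be told apart.
- The feature that opens the key step: without the aryl groups, C3 is a methyl carbinol flanked by a carboxyl carbon (C2) and a methylene–carboxyl unit (C4–C5). This is (S)-citramalic acid 1 in the right configuration, and its methylene carbon, as the enolate of the C5 ester, can take the C4 methyl from iodomethane 3 under the control of the neighbouring alkoxide.

## Retrosynthesis

**21 to 20.** The two phenolic O–H bonds are traced back to benzyl ethers in 20. The aryl groups enter as organolithium and organomagnesium reagents, so a base-stable mask is needed, and one hydrogenolysis removes both without acid or fluoride near the benzylic ring ethers. The forward step only has to distinguish aryl benzyl ethers from the two more hindered ring C–O bonds.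

**20 to 15 and 9.** The C5–aryl bond is cut; C5 becomes the lactol carbon of 15 and the aryl comes from bromide 9 as Grignard reagent 18.
- The neighbouring cut, C5–H (adding aryllithium 10 to the carbonyl of 14 and reducing ionically), is rejected. Nucleophiles attack five-membered oxocarbenium ions from the inside of the envelope, cis to a pseudoaxial alkoxy group and trans to an alkyl group on the carbon two bonds away. Both rules point to the face of the C3 oxygen, so a hydride would enter there and leave the aryl trans to the C4 methyl, which is the C5 epimer.
- With the aryl as the nucleophile the same preference gives the required 4,5-cis, 2,5-trans product.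
- Precursor 15 has one aryl group and one stereocentre fewer. The forward reaction needs both hydroxyls silylated (16), a mild route to the cation (bromo ether 17) and low temperature so that the C2–O bond does not ionise.

**15 to 14.** No skeletal bond is cut; the lactol is the partly reduced form of γ-lactone 14. The lactone is preferred as the stored intermediate because it is stable, locks C2, C3 and C4 in the ring and is reduced cleanly to the aldehyde oxidation state.

**14 to 12.** The acyl–O1 bond and the C2–H bond are cut. The lactone opens to hydroxy ester 13, whose C2 carbinol comes from aryl ketone 12 by hydride addition.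
- A ketone at C2 sits next to the free C3 hydroxyl, so a chelating hydride reagent can set C2 from the existing centre.
- Adding the aryl to a C2 aldehyde under the same chelate would give the C2 epimer, which is why the aryl is placed first and the hydrogen second.
- The forward step needs the five-membered zinc chelate to win over coordination to the ester.

**12 to 8 and 9.** The C2–aryl bond is cut: keto ester 12 comes from keto acid 11, which is the product of aryllithium 10 (from 9) and the morpholine amide of 8. An amide stops at the ketone stage. The C5 carboxyl must be a carboxylate while the aryllithium is present, which is why ester 7 is saponified to 8 first and the methyl ester is restored afterwards (11 to 12).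

**7 to 5 and 3 (key cut).** The C4–CH3 bond is cut, giving the citramalate derivative 5 and iodomethane 3.
- Against the C3–C4 cut (which would have to create the tertiary carbinol stereocentre) and the C3–CH3 cut (which needs C4 and C5 first), this cut keeps C3 as a purchased centre and lets it set C4 through a chelated alkoxide–enolate dianion 6.
- The precursor has no stereocentre other than C3.
- The forward reaction must make iodomethane enter on the face of the C3 methyl. A methyl ester at C2 is not clearly larger than methyl, so the C2 carboxyl is carried as the morpholine amide, which is bulkier and is also the later acyl donor.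

**5 to 1.** The two carboxyl groups of 1 are told apart through the α-hydroxy acid unit. It alone forms a five-membered acetonide (2), the free carboxyl is esterified (4), and the activated acetonide carbonyl is opened by morpholine (5). No bond at C3 is touched.

## Roads not taken

**Alternative 1:** The C3–O and C4–H bonds are cut, leading back to the C2-symmetric dihydrofuran A1, which already holds both aryl-bearing centres.
- Forward key step: Co(acac)2, phenylsilane and O2 transfer a hydrogen atom to one alkene carbon and oxygen to the other, giving A2, which is the same compound as 20.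
- Merits: the symmetry makes the regiochemistry irrelevant, two stereocentres arise in one step, and there is no carbonyl intermediate, so retro-aldol and C4 epimerisation do not arise. With A1 in hand this is clearly the shorter route.
- Weak points: the alkene is tetrasubstituted, the poorest substrate class for this hydration. The two new bonds must form on opposite faces (hydrogen anti to the C5 aryl, oxygen anti to the C2 aryl but syn to the new C4 methyl), and the planar C3 radical has no strong reason to choose. The C2–H and C5–H bonds of A1 are allylic, benzylic and next to oxygen, so loss of the two ring hydrogens and aromatisation of the ring under O2 is a real competitor. A1 itself needs an enantioselective synthesis.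
- Comparison: the chosen plan is longer, but each of its stereocentres is tied to the purchased C3 through a closed transition-state model instead of a radical preference.

**Alternative 2:** The C3–C4 bond is cut.
- Forward key step: ester A3 is enolised and silylated under chelation control (LiN(iPr)2, chlorotrimethylsilane) and rearranges through a chair (Ireland–Claisen) to acid A4, forming C3–C4 and both centres at once.
- Merits: for the C3/C4 pair alone this is the better-founded reaction. Chelated enolate geometry and chair transition states are well understood even for fully substituted α-alkoxy centres, whereas the chosen dianion methylation has to discriminate an amide from a methyl group.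
- Weak points: the anti relationship needed here requires A3 with a (Z)-trisubstituted aryl alkene and an enantiopure carbinol; the (Z) substituent sits axial in the chair and erodes selectivity. After the rearrangement the aryl-bearing alkene carbon has to be cut free oxidatively next to an electron-rich arene. C5 would then receive its hydrogen as hydride, the mode argued above to give the wrong epimer. The tertiary benzyl ether blocks chelation at C2 until it is removed.
- Comparison: the chosen plan buys C3, wastes no carbon and forms C5 with the aryl as nucleophile; its cost is the less certain face selection in step 4.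

**Alternative 3:** The C3–CH3 bond is cut.
- Forward key step: lactone A5 is deprotonated with LiN(iPr)2 and the enolate is methylated by iodomethane 3 trans to the C4 methyl, giving A6.
- Merits: alkylation of a lactone enolate anti to the adjacent substituent is dependable, probably more so than step 4 taken alone. A6 holds three of the four centres, and one hydrogenolysis at the end would remove all three benzyl groups.
- Weak points: A5 already contains the cis C4-methyl/C5-aryl pair, so the hardest relationship is moved into the synthesis of the starting lactone. C2 must then be finished by aryl addition to the lactone carbonyl of A6 and hydride delivery cis to the C4 methyl and C5 aryl, the more hindered face.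
- Comparison: the chosen plan has a weaker alkylation but a matched answer for C5 and C2, both controlled by the C3 oxygen.

Key step: step 4

Assumption: the dianion of 5 is taken to alkylate in the sense known for malate diesters (new group anti to the carbinol oxygen), with the amide in the role of the malate ester group; 1, 3 and 9 are purchased.

## Route

Step 1
Reactants: 1 (S)-citramalic acid
Product: 2 2-[(4S)-2,2,4-trimethyl-5-oxo-1,3-dioxolan-4-yl]acetic acid
Conditions: Me2C(OMe)2, TsOH·H2O (cat.), CH2Cl2, rt
Reagents that add atoms: 2,2-dimethoxypropane, COC(C)(C)OC
Why: Acid-catalysed acetal exchange closes the five-membered 1,3-dioxolan-4-one on the α-hydroxy acid unit in preference to a six-membered ring with the β-carboxyl, which leaves the C5 carboxyl free and distinguishes the two acids; no bond at the stereocentre is touched.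

Step 2
Reactants: 2 2-[(4S)-2,2,4-trimethyl-5-oxo-1,3-dioxolan-4-yl]acetic acid; 3 iodomethane
Product: 4 methyl 2-[(4S)-2,2,4-trimethyl-5-oxo-1,3-dioxolan-4-yl]acetate
Conditions: MeI, K2CO3, DMF, 0 °C → rt
Reagents that add atoms: none
Why: SN2 alkylation of the potassium carboxylate gives the methyl ester; the acetonide carbonyl has no α-hydrogen and is inert to K2CO3 in dry DMF.

Step 3
Reactants: 4 methyl 2-[(4S)-2,2,4-trimethyl-5-oxo-1,3-dioxolan-4-yl]acetate
Product: 5 methyl (3S)-3-hydroxy-3-methyl-4-(morpholin-4-yl)-4-oxobutanoate
Conditions: morpholine (3 equiv), THF, 60 °C
Reagents that add atoms: morpholine, C1COCCN1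
Why: Aminolysis of the activated dioxolanone carbonyl by a neutral secondary amine releases acetone and the free tertiary hydroxyl, while the unactivated methyl ester does not react at this temperature; the resulting amide is both the bulky spectator for step 4 and the acyl donor for step 6.

Step 4
Reactants: 5 methyl (3S)-3-hydroxy-3-methyl-4-(morpholin-4-yl)-4-oxobutanoate; 3 iodomethane
Product: 7 methyl (2R,3S)-3-hydroxy-2,3-dimethyl-4-(morpholin-4-yl)-4-oxobutanoate, via dianion 6 (not isolated)
Conditions: LiN(iPr)2 (2.2 equiv), THF, −78 → −20 °C; MeI (1.5 equiv), −78 → −10 °C; aq. HCl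
Reagents that add atoms: none
Why: This is a Fráter–Seebach alkylation: the first equivalent of LiN(iPr)2 forms the lithium alkoxide, the second removes a methylene proton to give the alkoxide–ester enolate dianion 6 in which lithium bridges the two oxygens in a six-membered chelate, and the enolate carbon then displaces iodide from iodomethane (SN2) to form the C4–CH3 bond. The closest known reaction is the dianion alkylation of malate diesters and other β-hydroxy esters, which places the new group anti to the carbinol oxygen. No ring is closed. The one new stereocentre, C4, is controlled by the C3 carbinol: in the chelate the two remaining substituents of C3, methyl and the carboxyl-derived group, lie on opposite faces of the enolate and iodomethane should enter on the face of the smaller one. The step therefore needs the carboxyl-derived group to outweigh methyl, which a methyl ester does not clearly do, and the morpholine amide is used because a tertiary amide on a quaternary carbon cannot turn its N-substituents away from the neighbouring enolate carbon and its carbonyl oxygen is held by the alkoxide lithium. Attack on the methyl face gives the (2R,3S) ester 7, in which the new methyl and the C3 oxygen are anti in the extended chain and cis on the future ring. Chemoselectivity rests on the order of acidities (hydroxyl, then ester α-CH2; the amide has no α-hydrogen) and on the low temperature, which keeps the monoalkoxide from retro-aldol cleavage before the second deprotonation and suppresses O-methylation.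

Step 5
Reactants: 7 methyl (2R,3S)-3-hydroxy-2,3-dimethyl-4-(morpholin-4-yl)-4-oxobutanoate
Product: 8 (2R,3S)-3-hydroxy-2,3-dimethyl-4-(morpholin-4-yl)-4-oxobutanoic acid
Conditions: LiOH·H2O, THF/H2O (3:1), 0 °C → rt; aq. HCl to pH 2
Reagents that add atoms: lithium hydroxide, [Li+].[OH-]
Why: Saponification (acyl substitution) frees the C5 carboxyl while the tertiary amide is untouched; in water the tertiary alkoxide concentration is too low for retro-aldol cleavage, and as a carboxylate this group will be inert to the aryllithium and will shield C4–H from deprotonation.

Step 6
Reactants: 8 (2R,3S)-3-hydroxy-2,3-dimethyl-4-(morpholin-4-yl)-4-oxobutanoic acid; 9 1-(benzyloxy)-4-bromo-2-methoxybenzene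
Product: 11 (2R,3S)-4-[4-(benzyloxy)-3-methoxyphenyl]-3-hydroxy-2,3-dimethyl-4-oxobutanoic acid, via aryllithium 10 (not isolated)
Conditions: 9 (3.5 equiv), n-BuLi (3.4 equiv), THF, −78 °C; then 8 in THF, −78 → −20 °C; aq. HCl to pH 3
Reagents that add atoms: none
Why: Bromine–lithium exchange gives 10; two equivalents deprotonate the acid and the hydroxyl and a third adds to the morpholine amide to give a tetrahedral lithium alkoxide that is stable in the cold and releases the ketone only on acidic work-up, so one aryl group is introduced (acylation of an organolithium by a tertiary amide). Lithium carboxylates do not add aryllithiums at these temperatures.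

Step 7
Reactants: 11 (2R,3S)-4-[4-(benzyloxy)-3-methoxyphenyl]-3-hydroxy-2,3-dimethyl-4-oxobutanoic acid; 3 iodomethane
Product: 12 methyl (2R,3S)-4-[4-(benzyloxy)-3-methoxyphenyl]-3-hydroxy-2,3-dimethyl-4-oxobutanoate
Conditions: MeI, KHCO3, DMF, rt
Reagents that add atoms: none
Why: SN2 alkylation of the carboxylate under nearly neutral conditions gives the open-chain methyl ester (acid-catalysed esterification of a γ-keto acid can give the cyclic pseudo-ester) and avoids the alkoxide that would start retro-aldol cleavage of the β-hydroxy ester.

Step 8
Reactants: 12 methyl (2R,3S)-4-[4-(benzyloxy)-3-methoxyphenyl]-3-hydroxy-2,3-dimethyl-4-oxobutanoate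
Product: 14 (3R,4S,5R)-5-[4-(benzyloxy)-3-methoxyphenyl]-4-hydroxy-3,4-dimethyloxolan-2-one, via diol ester 13 (not isolated)
Conditions: Zn(BH4)2, Et2O, −20 → 0 °C; H2O; then PPTS (cat.), CH2Cl2, rt
Reagents that add atoms: none
Why: Chelation-controlled reduction of an α-hydroxy ketone: zinc ties the ketone oxygen and the C3 hydroxyl into a five-membered chelate, C3 then shows its methyl group on one face and the branched chain on the other, and hydride adds from the methyl face to set C2 (4R in 13). The new benzylic hydroxyl closes the γ-lactone on the methyl ester under mild acid (5-exo-trig acyl substitution), which also protects C2–O as an acyl oxygen.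

Step 9
Reactants: 14 (3R,4S,5R)-5-[4-(benzyloxy)-3-methoxyphenyl]-4-hydroxy-3,4-dimethyloxolan-2-one
Product: 15 (3R,4S,5R)-5-[4-(benzyloxy)-3-methoxyphenyl]-3,4-dimethyloxolane-2,4-diol (mixture of anomers at the lactol carbon)
Conditions: i-Bu2AlH (2.5 equiv), CH2Cl2, −78 °C; aq. potassium sodium tartrate
Reagents that add atoms: none
Why: Partial reduction of a γ-lactone stops at the aluminium lactolate at −78 °C and gives the lactol on work-up; the free tertiary hydroxyl only consumes one equivalent of hydride, and the anomeric mixture is of no consequence because the next step passes through the cation.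

Step 10
Reactants: 15 (3R,4S,5R)-5-[4-(benzyloxy)-3-methoxyphenyl]-3,4-dimethyloxolane-2,4-diol; 9 1-(benzyloxy)-4-bromo-2-methoxybenzene
Product: 20 (2R,3S,4S,5S)-2,5-bis[4-(benzyloxy)-3-methoxyphenyl]-3,4-dimethyloxolan-3-ol, via bis(trimethylsilyl) ether 16 (not isolated), via anomeric bromide 17 (not isolated), via arylmagnesium bromide 18 (not isolated), via silyl ether 19 (not isolated)
Conditions: (Me3Si)2NH, Me3SiOTf (cat.), CH2Cl2, rt, then evaporation; Me3SiBr, CH2Cl2, −60 °C; 18 (from 9 and Mg, THF), Li2CuCl4 (cat.), −60 → −20 °C; then K2CO3 (cat.), MeOH, rt
Reagents that add atoms: none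
Why: Silylation masks both hydroxyls, Me3SiBr exchanges the anomeric silyloxy group for bromide, and the copper-catalysed aryl Grignard reagent substitutes the α-bromo ether through its oxocarbenium ion, a known way to trans-2,5-diaryl tetrahydrofurans. C5 is set by inside attack on the envelope that has C3 as the flap with its silyloxy group pseudoaxial and both methyl groups pseudoequatorial, so the aryl enters opposite to the C3 methyl and the C2 aryl, on the face of the C4 methyl. Methanolysis then removes the tertiary trimethylsilyl ether.

Step 11
Reactants: 20 (2R,3S,4S,5S)-2,5-bis[4-(benzyloxy)-3-methoxyphenyl]-3,4-dimethyloxolan-3-ol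
Product: 21 (2R,3S,4S,5S)-2,5-bis(4-hydroxy-3-methoxyphenyl)-3,4-dimethyloxolan-3-ol
Conditions: H2 (1 atm), 10% Pd/C, EtOAc, rt
Reagents that add atoms: none
Why: Hydrogenolysis of the two aryl benzyl ethers; the unhindered ArO–CH2Ph bonds should cleave faster than the two secondary, flanked ring C–O bonds, so the reaction is stopped when debenzylation is complete, and no stereocentre is involved.

## Compound list

1 | (S)-citramalic acid, (2S)-2-hydroxy-2-methylbutanedioic acid | C[C@](O)(CC(=O)O)C(=O)O | starting material
2 | 2-[(4S)-2,2,4-trimethyl-5-oxo-1,3-dioxolan-4-yl]acetic acid | C[C@@]1(CC(=O)O)OC(C)(C)OC1=O | intermediate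
3 | iodomethane | CI | starting material
4 | methyl 2-[(4S)-2,2,4-trimethyl-5-oxo-1,3-dioxolan-4-yl]acetate | C[C@@]1(CC(=O)OC)OC(C)(C)OC1=O | intermediate
5 | methyl (3S)-3-hydroxy-3-methyl-4-(morpholin-4-yl)-4-oxobutanoate | COC(=O)C[C@](C)(O)C(=O)N1CCOCC1 | intermediate
6 | dilithium alkoxide–ester enolate of 5 (chelated dianion, enolate oxygen cis to C3) | CO/C(O[Li])=C/[C@](C)(O[Li])C(=O)N1CCOCC1 | intermediate
7 | methyl (2R,3S)-3-hydroxy-2,3-dimethyl-4-(morpholin-4-yl)-4-oxobutanoate | COC(=O)[C@H](C)[C@](C)(O)C(=O)N1CCOCC1 | intermediate
8 | (2R,3S)-3-hydroxy-2,3-dimethyl-4-(morpholin-4-yl)-4-oxobutanoic acid | OC(=O)[C@H](C)[C@](C)(O)C(=O)N1CCOCC1 | intermediate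
9 | 1-(benzyloxy)-4-bromo-2-methoxybenzene | COc1cc(Br)ccc1OCc1ccccc1 | starting material
10 | [4-(benzyloxy)-3-methoxyphenyl]lithium | COc1cc([Li])ccc1OCc1ccccc1 | intermediate
11 | (2R,3S)-4-[4-(benzyloxy)-3-methoxyphenyl]-3-hydroxy-2,3-dimethyl-4-oxobutanoic acid | OC(=O)[C@H](C)[C@](C)(O)C(=O)c1ccc(OCc2ccccc2)c(OC)c1 | intermediate
12 | methyl (2R,3S)-4-[4-(benzyloxy)-3-methoxyphenyl]-3-hydroxy-2,3-dimethyl-4-oxobutanoate | COC(=O)[C@H](C)[C@](C)(O)C(=O)c1ccc(OCc2ccccc2)c(OC)c1 | intermediate
13 | methyl (2R,3S,4R)-4-[4-(benzyloxy)-3-methoxyphenyl]-3,4-dihydroxy-2,3-dimethylbutanoate | COC(=O)[C@H](C)[C@](C)(O)[C@H](O)c1ccc(OCc2ccccc2)c(OC)c1 | intermediate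
14 | (3R,4S,5R)-5-[4-(benzyloxy)-3-methoxyphenyl]-4-hydroxy-3,4-dimethyloxolan-2-one | O=C1O[C@H](c2ccc(OCc3ccccc3)c(OC)c2)[C@@](C)(O)[C@H]1C | intermediate
15 | (3R,4S,5R)-5-[4-(benzyloxy)-3-methoxyphenyl]-3,4-dimethyloxolane-2,4-diol (anomeric mixture) | OC1O[C@H](c2ccc(OCc3ccccc3)c(OC)c2)[C@@](C)(O)[C@H]1C | intermediate
16 | 2,4-bis(trimethylsilyl) ether of 15 | C[Si](C)(C)OC1O[C@H](c2ccc(OCc3ccccc3)c(OC)c2)[C@@](C)(O[Si](C)(C)C)[C@H]1C | intermediate
17 | anomeric bromide of 16 (bromine in place of the lactol trimethylsilyloxy group) | BrC1O[C@H](c2ccc(OCc3ccccc3)c(OC)c2)[C@@](C)(O[Si](C)(C)C)[C@H]1C | intermediate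
18 | [4-(benzyloxy)-3-methoxyphenyl]magnesium bromide | COc1cc([Mg]Br)ccc1OCc1ccccc1 | intermediate
19 | 3-O-trimethylsilyl ether of 20 | COc1cc([C@H]2O[C@H](c3ccc(OCc4ccccc4)c(OC)c3)[C@@](C)(O[Si](C)(C)C)[C@H]2C)ccc1OCc1ccccc1 | intermediate
20 | (2R,3S,4S,5S)-2,5-bis[4-(benzyloxy)-3-methoxyphenyl]-3,4-dimethyloxolan-3-ol | COc1cc([C@H]2O[C@H](c3ccc(OCc4ccccc4)c(OC)c3)[C@@](C)(O)[C@H]2C)ccc1OCc1ccccc1 | intermediate
21 | (2R,3S,4S,5S)-2,5-bis(4-hydroxy-3-methoxyphenyl)-3,4-dimethyloxolan-3-ol (CNP0234919.3) | COc1cc([C@H]2O[C@H](c3ccc(O)c(OC)c3)[C@@](C)(O)[C@H]2C)ccc1O | target

## Step count and least certain steps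

Total: 11 steps. Longest linear sequence: 11 steps (1 to 21); bromide 9 is used as purchased in steps 6 and 10.

**Step 4 (key step).**
- What may go wrong: poor or reversed facial selectivity, because the only difference between the two faces of the enolate is amide against methyl on a quaternary alkoxide carbon; the monoalkoxide may also fragment by retro-aldol before the second deprotonation.
- Fallback: use the same facial bias with a proton as the electrophile. Starting from 5, if iodomethane enters mainly on the amide face, the main product is the C2 epimer methyl (2S,3S)-3-hydroxy-2,3-dimethyl-4-(morpholin-4-yl)-4-oxobutanoate F1. F1 is deprotonated again with LiN(iPr)2 (2.2 equiv) to the tetrasubstituted dilithium alkoxide–enolate F2 and protonated at −78 °C with a hindered phenol. The proton then enters on the face the methyl group had chosen, which gives 7, where the route is rejoined. If selectivity is merely low, the epimers are separated and F1 is recycled in the same way.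

**Step 10.**
- What may go wrong: loss of face selectivity at C5, since the aryl must enter next to the C4 methyl; loss of HBr from the bromo ether to a dihydrofuran under the basic Grignard reagent; ionisation of the benzylic C2–O bond by the Lewis-acidic salts.
- Fallback: replace external attack on a silyl-protected cation by delivery from the C3 oxygen. Lactol 15 is condensed with benzenesulfinic acid (CaCl2, CH2Cl2) to the anomeric phenyl sulfone with free tertiary hydroxyl F3, a storable solid. Treatment with 18 and ZnBr2 in THF first forms the C3 zinc alkoxide, ZnBr2 then ionises the sulfone, and the arylzinc held on the lower face transfers its aryl to C5, returning to the route at 20.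

**Step 6.**
- What may go wrong: incomplete addition, because the amide is hindered, flanked by an alkoxide and part of a sparingly soluble trilithium salt; warming to force it invites attack on the carboxylate or a second addition.
- Fallback: form the C2–aryl bond at the aldehyde oxidation state. Starting from 7, Cp2Zr(H)Cl in THF reduces the tertiary amide to the aldehyde methyl (2R,3S)-3-hydroxy-2,3-dimethyl-4-oxobutanoate F4 without touching the ester. Reagent 18 adds to the aldehyde at −78 °C to give the diol ester as a mixture of C4 epimers F5. Immediate oxidation of the benzylic alcohol with 2-iodoxybenzoic acid in DMSO (which does not cleave 1,2-diols) gives 12, where the route is rejoined; 8 and 11 are bypassed.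

**Step 8.**
- What may go wrong: erosion of chelation control if zinc binds the C3 hydroxyl together with the ester carbonyl (six-membered chelate) instead of the ketone, which leaves the ketone to react through an open transition state.
- Fallback: change from substrate control to reagent control. Ketone 12 is reduced with BH3·SMe2 and the enantiomer of the 2-methyl-CBS-oxazaborolidine catalyst that delivers hydride to the required face (Corey–Bakshi–Shibata reduction; the tertiary hydroxyl is tied up as its borate in the flask). Lactonisation as before gives 14; no new compound is involved.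

## Further compounds

F1 | step 4 | methyl (2S,3S)-3-hydroxy-2,3-dimethyl-4-(morpholin-4-yl)-4-oxobutanoate | COC(=O)[C@@H](C)[C@](C)(O)C(=O)N1CCOCC1
F2 | step 4 | dilithium alkoxide–ester enolate of F1 (tetrasubstituted enolate, enolate oxygen cis to C3) | CO/C(O[Li])=C(\C)[C@](C)(O[Li])C(=O)N1CCOCC1
F3 | step 10 | anomeric phenyl sulfone of 15: (2R,3S,4R)-5-(benzenesulfonyl)-2-[4-(benzyloxy)-3-methoxyphenyl]-3,4-dimethyloxolan-3-ol, anomeric mixture | O=S(=O)(c1ccccc1)C1O[C@H](c2ccc(OCc3ccccc3)c(OC)c2)[C@@](C)(O)[C@H]1C
F4 | step 6 | methyl (2R,3S)-3-hydroxy-2,3-dimethyl-4-oxobutanoate | COC(=O)[C@H](C)[C@](C)(O)C=O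
F5 | step 6 | methyl (2R,3S)-4-[4-(benzyloxy)-3-methoxyphenyl]-3,4-dihydroxy-2,3-dimethylbutanoate, mixture of C4 epimers | COC(=O)[C@H](C)[C@](C)(O)C(O)c1ccc(OCc2ccccc2)c(OC)c1
F0 | step 8 | none | none
A1 | alternative 1 | (2R,5R)-2,5-bis[4-(benzyloxy)-3-methoxyphenyl]-3,4-dimethyl-2,5-dihydrofuran | [C@H]1(c2ccc(OCc3ccccc3)c(OC)c2)O[C@H](c2ccc(OCc3ccccc3)c(OC)c2)C(C)=C1C
A2 | alternative 1 | (2R,3S,4S,5S)-2,5-bis[4-(benzyloxy)-3-methoxyphenyl]-3,4-dimethyloxolan-3-ol (identical with 20) | [C@H]1(c2ccc(OCc3ccccc3)c(OC)c2)O[C@H](c2ccc(OCc3ccccc3)c(OC)c2)[C@@](C)(O)[C@H]1C
A3 | alternative 2 | (2S,3Z)-3-[4-(benzyloxy)-3-methoxyphenyl]pent-3-en-2-yl (2S)-2-(benzyloxy)propanoate | C[C@H](OCc1ccccc1)C(=O)O[C@@H](C)/C(c1ccc(OCc2ccccc2)c(OC)c1)=C\C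
A4 | alternative 2 | (2S,3S,4Z)-2-(benzyloxy)-4-[4-(benzyloxy)-3-methoxyphenyl]-2,3-dimethylhex-4-enoic acid | OC(=O)[C@@](C)(OCc1ccccc1)[C@@H](C)/C(c1ccc(OCc2ccccc2)c(OC)c1)=C/C
A5 | alternative 3 | (4S,5S)-3-(benzyloxy)-5-[4-(benzyloxy)-3-methoxyphenyl]-4-methyloxolan-2-one (either C3 epimer) | O=C1O[C@H](c2ccc(OCc3ccccc3)c(OC)c2)[C@H](C)C1OCc1ccccc1
A6 | alternative 3 | (3S,4S,5S)-3-(benzyloxy)-5-[4-(benzyloxy)-3-methoxyphenyl]-3,4-dimethyloxolan-2-one | O=C1O[C@H](c2ccc(OCc3ccccc3)c(OC)c2)[C@H](C)[C@]1(C)OCc1ccccc1
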